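4 questions are asked of 3 flasks, and each turns on the share of target in target plus cross product at the end, a selectivity.

| flask | starting material | coupling partner | second substrate | protic impurity | remark | time |
|---|---|---|---|---|---|---|
| west | 0.26 M | 1.3 equiv | 0.50 equiv | 0.026 M | run made earlier |  |
| south | 0.26 M | 1.8 equiv | 0.50 equiv | 0.026 M | run made earlier |  |
| north-east | 0.26 M | 2.9 equiv | 0.50 equiv | 0.026 M | run made earlier |  |
| north-west | 0.26 M | 1.3 equiv | 0.50 equiv | 0.013 M | run made earlier |  |
| Sunday's | 0.26 M | 1.30 equiv | 0.500 equiv | 0.0260 M | everything together at the start | 2.5 d |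
| Thursday's | 0.26 M (fed, over 25 h) | 1.30 equiv | 0.500 equiv | 0.0260 M | all else is in the flask from the start; the feed brings no volume worth counting | 2.5 d |
| Monday's | 0.26 M | 1.30 equiv | 0.500 equiv (fed, over 25 h) | 0.0260 M | all else is in the flask from the start; the feed brings no volume worth counting | 2.5 d |

1. the flask that comes out highest in share of target in target plus cross product, or "all alike" when all lie within 1.5 percentage points (Sunday's / Thursday's / Monday's / all alike)
2. share of target in target plus cross product at the end, Sunday's
3. share of target in target plus cross product at the end, Thursday's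
4. share of target in target plus cross product at the end, Monday's



west run (percent of the starting material charged)

| time / d | target / % | cross product / % | starting material / % |
|---|---|---|---|
| 0.208 | 23.1 | 41.5 | 18.3 |
| 0.333 | 21.6 | 43.1 | 16.9 |
| 0.500 | 20.7 | 45.0 | 16.7 |
| 0.625 | 20.2 | 43.8 | 14.9 |
| 1.04 | 17.0 | 44.2 | 15.8 |
| 1.67 | 17.7 | 42.8 | 15.0 |
| 2.50 | 18.1 | 43.1 | 13.9 |

south run (percent of the starting material charged)

| time / h | target / % | cross product / % | starting material / % |
|---|---|---|---|
| 2.50 | 32.0 | 43.0 | 15.9 |
| 8.00 | 22.8 | 42.1 | 12.5 |
| 15.0 | 20.8 | 44.1 | 9.9 |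
| 20.0 | 21.0 | 41.2 | 12.3 |
| 30.0 | 20.8 | 42.1 | 10.8 |
| 40.0 | 20.3 | 43.1 | 8.8 |
| 50.0 | 18.6 | 43.6 | 10.3 |

north-east run (percent of the starting material charged)

| time / h | target / % | cross product / % | starting material / % |
|---|---|---|---|
| 6.00 | 28.6 | 39.9 | 9.4 |
| 15.0 | 24.9 | 40.4 | 8.0 |
| 20.0 | 23.9 | 41.3 | 7.0 |
| 30.0 | 22.2 | 40.2 | 7.3 |
| 40.0 | 22.0 | 40.0 | 8.0 |
| 50.0 | 24.7 | 39.9 | 5.4 |

north-west run (percent of the starting material charged)

| time / h | target / % | cross product / % | starting material / % |
|---|---|---|---|
| 10.0 | 19.4 | 44.9 | 14.6 |
| 20.0 | 17.3 | 46.0 | 15.2 |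
| 30.0 | 18.7 | 47.3 | 13.2 |
| 40.0 | 16.4 | 46.5 | 15.7 |
| 50.0 | 18.0 | 46.9 | 13.2 |

(standard deviation of a reading: 1 percentage point)

West has Sunday's charges, so I take the mean of its last 3 readings as my base: target 17.6%, cross product 43.4%, share 28.9%.

First I ask what each number is worth. Coupling partner matters moderately: north-east, at 2.9 equiv, reads a share of 36.5%, but the new flasks stay at 1.30 equiv. North-west, with half of the impurity, reads 27.4%. The number to know well is where second substrate goes: with west's target held, the share reaches the symmetric point of one half when the fraction becoming cross product falls to 0.352.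

West reads 0.867 for this capture, the fraction of the second substrate charge ending as cross product. Its shortfall reads 0.133, and north-west's reads 0.0620, so I guess that impurity takes the missing second substrate. The impurity charge is 0.200 of the second substrate charge. For Thursday's I assume it takes that whole amount, one for one, and I count no other taker, which puts my capture at 0.800. With west's target, my reckoning gives Thursday's a share of 30.6%.

The forecast names Thursday's, with 29% for Sunday's, 33% for Thursday's and 27% for Monday's. It expects “less early loss and a bit less cross product” on Thursday's. Its Thursday's figure stands above mine.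

Thursday's comes out highest at 50.9%, with Sunday's at 29.3% and Monday's at 32.0%.

    starting material + coupling partner ⇌ target (K = 5.50 M⁻¹, k = 0.00180 M⁻¹ s⁻¹)
    target ⇌ isomer of the product (K = 1.30, k = 3.70 × 10⁻⁵ s⁻¹)
    second substrate + protic impurity → quenched substrate (k = 0.0120 M⁻¹ s⁻¹)
    second substrate + coupling partner → second product (k = 1.20 × 10⁻⁴ M⁻¹ s⁻¹)
    starting material + second substrate → cross product (k = 0.0120 M⁻¹ s⁻¹)

Thursday's capture is 0.435, against my 0.800: 0.200 of its second substrate became quenched substrate and 0.365 became second product. In the neighbour of Sunday's with 0.200 equiv of second substrate, west's capture and that flask's target of 25.2% reckon a share of 59.2%; that flask gives 58.8%.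

The numbers in the tables are simulated on assumed constants; noise was put on by code.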